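**Retrosynthetic overview**

1. Feature the plan rests on: in the 14-membered carbocycle (ring carbons C1–C14: C1 carries the exocyclic CH2, C2–C4 are CH2, C5 is CHMe, C6 CH–OH, C7/C8 the cis-γ-lactone fusion, C9 CH2, C10/C11 the epoxide, C12/C13 CH2, C14 CH–OH), C1 is the central carbon of an allyl unit H2C=C1(C14)–C2H2 whose two CH2 ends are equivalent, so the C2–C3 bond can be made by allylic alkylation with no regiochemical question.
2. Endgame: target ⇐ desilylation ⇐ lactone α-methylenation ⇐ Shi epoxidation of C10=C11 ⇐ reductive desulfonylation ⇐ palladium-catalysed C2–C3 closure of an acyclic allylic carbonate carrying a bis(phenylsulfonyl)methyl terminus.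
3. Acyclic precursor ⇐ cis-lactone by conjugate reduction of a butenolide ⇐ vinylogous Mukaiyama aldol (C6–C7) of a 4-substituted 2-silyloxyfuran with an α-methyl aldehyde that already holds the bis-sulfone.
4. Silyloxyfuran ⇐ Stille coupling (C8–C9) of a stannyl furanone with an allylic bromide made from geranyl acetate (allylic oxidation, Sharpless epoxidation for C14, epoxide-to-methylene-alcohol isomerisation); aldehyde ⇐ (R)-3-bromo-2-methylpropan-1-ol and bis(phenylsulfonyl)methane.
5. Ring order: γ-lactone first (as butenolide, steps 8–15), 14-membered carbocycle second (step 18), oxirane last (step 20).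

Key step: step 18

Remark: TBS is tert-butyldimethylsilyl; 4-bromofuran-2(5H)-one, hexabutylditin and (R)-3-bromo-2-methylpropan-1-ol are taken as purchased, and the locants C1–C14 are those defined in line 1.

**Route**

Step 1
Reactants: 1 geranyl acetate
Product: 2 (2E,6E)-8-hydroxy-3,7-dimethylocta-2,6-dien-1-yl acetate
Conditions: SeO2 (cat.), t-BuOOH, salicylic acid (cat.), CH2Cl2, rt
Reagents that add atoms: tert-butyl hydroperoxide, CC(C)(C)OO
Why: Selenium dioxide allylic oxidation (ene reaction then [2,3]-shift, t-BuOOH as terminal oxidant) should hydroxylate the (E)-methyl of the electron-rich terminal alkene and leave the acetate-deactivated inner alkene alone.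

Step 2
Reactants: 2 (2E,6E)-8-hydroxy-3,7-dimethylocta-2,6-dien-1-yl acetate
Product: 3 (2E)-5-[(2R,3R)-3-(hydroxymethyl)-3-methyloxiran-2-yl]-3-methylpent-2-en-1-yl acetate
Conditions: Ti(OiPr)4 (cat.), D-(−)-diethyl tartrate (cat.), t-BuOOH, 4 Å molecular sieves, CH2Cl2, −20 °C
Reagents that add atoms: tert-butyl hydroperoxide, CC(C)(C)OO
Why: Sharpless asymmetric epoxidation of the primary allylic alcohol, where the D-(−)-tartrate should give the (2R,3R)-epoxide (mirror image of the (2S,3S) sense of the L-(+)-ester with E-allylic alcohols) and so fixes the C14 oxygen centre, while the alkene without an allylic hydroxyl is not touched.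

Step 3
Reactants: 3 (2E)-5-[(2R,3R)-3-(hydroxymethyl)-3-methyloxiran-2-yl]-3-methylpent-2-en-1-yl acetate
Product: 4 (2E)-5-[(2R,3R)-3-{[(tert-butyldimethylsilyl)oxy]methyl}-3-methyloxiran-2-yl]-3-methylpent-2-en-1-yl acetate
Conditions: TBSCl, imidazole, CH2Cl2, 0 °C to rt
Reagents that add atoms: tert-butyldimethylsilyl chloride, CC(C)(C)[Si](C)(C)Cl
Why: Standard silylation of the primary alcohol under non-basic conditions (no epoxide migration), which masks the oxygen that later becomes the carbonate.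

Step 4
Reactants: 4 (2E)-5-[(2R,3R)-3-{[(tert-butyldimethylsilyl)oxy]methyl}-3-methyloxiran-2-yl]-3-methylpent-2-en-1-yl acetate
Product: 5 (2E)-5-[(2R,3R)-3-{[(tert-butyldimethylsilyl)oxy]methyl}-3-methyloxiran-2-yl]-3-methylpent-2-en-1-ol
Conditions: K2CO3 (cat.), MeOH, 0 °C to rt
Reagents that add atoms: none
Why: Carbonate-catalysed transesterification removes the acetate, which an aluminium amide would enolise in the next step, and leaves the epoxide and the silyl ether intact.

Step 5
Reactants: 5 (2E)-5-[(2R,3R)-3-{[(tert-butyldimethylsilyl)oxy]methyl}-3-methyloxiran-2-yl]-3-methylpent-2-en-1-ol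
Product: 6 (2E,6R)-7-{[(tert-butyldimethylsilyl)oxy]methyl}-3-methylocta-2,7-diene-1,6-diol
Conditions: Et2Al(TMP) (4 equiv; from 2,2,6,6-tetramethylpiperidine, n-BuLi, Et2AlCl), toluene, 0 °C to rt; aq. work-up
Reagents that add atoms: none
Why: Epoxide-to-allylic-alcohol isomerisation by the bulky aluminium amide, a syn-elimination that should break the C–O bond at the tertiary carbon with loss of a methyl proton to give the 1,1-disubstituted alkene, so the secondary C14–O bond and its configuration are untouched and the free hydroxyl only uses one equivalent of reagent.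

Step 6
Reactants: 6 (2E,6R)-7-{[(tert-butyldimethylsilyl)oxy]methyl}-3-methylocta-2,7-diene-1,6-diol
Product: 8 (3R,6E)-8-bromo-2-{[(tert-butyldimethylsilyl)oxy]methyl}-6-methylocta-1,6-dien-3-ol, via allylic mesylate 7 (not isolated)
Conditions: MsCl, Et3N, THF, −45 °C; then LiBr, THF, −45 to 0 °C
Reagents that add atoms: lithium bromide, [Li+].[Br-]; methanesulfonyl chloride, CS(=O)(=O)Cl (its atoms stay only in intermediate 7)
Why: Low-temperature mesylation should discriminate the unhindered primary allylic alcohol from the hindered secondary one, and bromide displaces the mesylate in situ by SN2 with the E-alkene geometry kept.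

Step 7
Reactants: 8 (3R,6E)-8-bromo-2-{[(tert-butyldimethylsilyl)oxy]methyl}-6-methylocta-1,6-dien-3-ol
Product: 9 (3R,6E)-8-bromo-3-[(tert-butyldimethylsilyl)oxy]-2-{[(tert-butyldimethylsilyl)oxy]methyl}-6-methylocta-1,6-diene
Conditions: TBSOTf, 2,6-lutidine, CH2Cl2, −78 °C
Reagents that add atoms: tert-butyldimethylsilyl triflate, CC(C)(C)[Si](C)(C)OS(=O)(=O)C(F)(F)F
Why: Silyl triflate silylation of the hindered secondary alcohol with a non-nucleophilic base leaves the allylic bromide intact and stops the hydroxyl from attacking the π-allyl complex of the next coupling.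

Step 8
Reactants: 10 4-bromofuran-2(5H)-one; 11 hexabutylditin
Product: 12 4-(tributylstannyl)furan-2(5H)-one
Conditions: Pd(PPh3)4 (cat.), toluene, 100 °C
Reagents that add atoms: none
Why: Palladium-catalysed stannylation of the vinyl bromide with the distannane (oxidative addition, Sn–Sn transmetallation, reductive elimination), a standard reaction of β-bromo enoates.

Step 9
Reactants: 9 (3R,6E)-8-bromo-3-[(tert-butyldimethylsilyl)oxy]-2-{[(tert-butyldimethylsilyl)oxy]methyl}-6-methylocta-1,6-diene; 12 4-(tributylstannyl)furan-2(5H)-one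
Product: 13 4-[(2E,6R)-6-[(tert-butyldimethylsilyl)oxy]-7-{[(tert-butyldimethylsilyl)oxy]methyl}-3-methylocta-2,7-dien-1-yl]furan-2(5H)-one
Conditions: Pd2(dba)3 (tris(dibenzylideneacetone)dipalladium, cat.), AsPh3 (cat.), THF, 50 °C
Reagents that add atoms: none
Why: Stille coupling of a vinylstannane with a primary allylic bromide, in which the allylpalladium intermediate couples at its unsubstituted end to form C8–C9 with the E-trisubstituted alkene kept, while silyl ethers do not ionise under zerovalent palladium.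

Step 10
Reactants: 13 4-[(2E,6R)-6-[(tert-butyldimethylsilyl)oxy]-7-{[(tert-butyldimethylsilyl)oxy]methyl}-3-methylocta-2,7-dien-1-yl]furan-2(5H)-one
Product: 14 2-[(tert-butyldimethylsilyl)oxy]-4-[(2E,6R)-6-[(tert-butyldimethylsilyl)oxy]-7-{[(tert-butyldimethylsilyl)oxy]methyl}-3-methylocta-2,7-dien-1-yl]furan
Conditions: TBSOTf, Et3N, CH2Cl2, 0 °C
Reagents that add atoms: tert-butyldimethylsilyl triflate, CC(C)(C)[Si](C)(C)OS(=O)(=O)C(F)(F)F
Why: Soft enolisation of the butenolide at its ring γ-CH2 gives the aromatic 2-silyloxyfuran, which is favoured over deprotonation at the exocyclic C9 position.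

Step 11
Reactants: 15 (R)-3-bromo-2-methylpropan-1-ol; 16 bis(phenylsulfonyl)methane
Product: 18 (S)-2-methyl-4,4-bis(phenylsulfonyl)butan-1-ol, via sodium bis(phenylsulfonyl)methanide 17 (not isolated)
Conditions: 16 (2 equiv), NaH, DMF, 0 °C to rt; then 15, NaI (cat.), 80 °C
Reagents that add atoms: none
Why: SN2 alkylation of the stabilised bis-sulfonyl carbanion (pKa about 12) with the primary bromide, helped by in situ Finkelstein exchange; the carbanion is too weak a base to deprotonate the alcohol and the stereocentre is not involved.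

Step 12
Reactants: 18 (S)-2-methyl-4,4-bis(phenylsulfonyl)butan-1-ol
Product: 19 (S)-2-methyl-4,4-bis(phenylsulfonyl)butanal
Conditions: Dess–Martin periodinane, CH2Cl2, 0 °C to rt
Reagents that add atoms: none
Why: Dess–Martin oxidation is neutral and fast, so the α-stereocentre and the acidic bis-sulfone CH should be undisturbed; the aldehyde is used at once.

Step 13
Reactants: 14 2-[(tert-butyldimethylsilyl)oxy]-4-substituted furan; 19 (S)-2-methyl-4,4-bis(phenylsulfonyl)butanal
Product: 20 (5R)-5-[(1R,2S)-1-hydroxy-2-methyl-4,4-bis(phenylsulfonyl)butyl]-4-[(2E,6R)-6-[(tert-butyldimethylsilyl)oxy]-7-{[(tert-butyldimethylsilyl)oxy]methyl}-3-methylocta-2,7-dien-1-yl]furan-2(5H)-one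
Conditions: BF3·OEt2, CH2Cl2, −78 °C; pH 7 buffer
Reagents that add atoms: none
Why: Vinylogous Mukaiyama aldol at the furan γ-carbon, where the aldehyde face should follow Felkin–Anh control from the α-methyl centre (C5/C6 syn) and the furan face the threo preference of Lewis-acid silyloxyfuran additions through an open transition state (C6/C7 syn), giving the (6R,7R) adduct with minor diastereomers removed by chromatography.

Step 14
Reactants: 20 hydroxy butenolide
Product: 21 (5R)-5-[(1R,2S)-1-[(tert-butyldimethylsilyl)oxy]-2-methyl-4,4-bis(phenylsulfonyl)butyl]-4-[(2E,6R)-6-[(tert-butyldimethylsilyl)oxy]-7-{[(tert-butyldimethylsilyl)oxy]methyl}-3-methylocta-2,7-dien-1-yl]furan-2(5H)-one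
Conditions: TBSOTf, 2,6-lutidine, CH2Cl2, −78 °C
Reagents that add atoms: tert-butyldimethylsilyl triflate, CC(C)(C)[Si](C)(C)OS(=O)(=O)C(F)(F)F
Why: Silyl triflate silylation of the secondary alcohol at −78 °C with 2,6-lutidine, a base too weak to re-enolise the butenolide, so C7 should not epimerise.

Step 15
Reactants: 21 silylated butenolide
Product: 22 (4S,5R)-5-[(1R,2S)-1-[(tert-butyldimethylsilyl)oxy]-2-methyl-4,4-bis(phenylsulfonyl)butyl]-4-[(2E,6R)-6-[(tert-butyldimethylsilyl)oxy]-7-{[(tert-butyldimethylsilyl)oxy]methyl}-3-methylocta-2,7-dien-1-yl]dihydrofuran-2(3H)-one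
Conditions: Cu(OAc)2·H2O (cat.), 1,2-bis(diphenylphosphino)benzene (cat.), (EtO)2MeSiH, t-BuOH, toluene, 0 °C to rt
Reagents that add atoms: none
Why: Copper hydride conjugate reduction of the β,β-disubstituted butenolide, chemoselective over isolated alkenes, sulfones and silyl ethers, with hydride delivered to C8 anti to the bulky C7 side chain so that C7–H and C8–H end up cis (8S) after protonation of the enolate by t-BuOH.

Step 16
Reactants: 22 cis-lactone with three TBS ethers
Product: 23 (4S,5R)-5-[(1R,2S)-1-[(tert-butyldimethylsilyl)oxy]-2-methyl-4,4-bis(phenylsulfonyl)butyl]-4-[(2E,6R)-6-[(tert-butyldimethylsilyl)oxy]-7-(hydroxymethyl)-3-methylocta-2,7-dien-1-yl]dihydrofuran-2(3H)-one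
Conditions: HF·pyridine, pyridine, THF, 0 °C
Reagents that add atoms: none
Why: Buffered HF·pyridine should cleave the unhindered primary allylic silyl ether much faster than the two hindered secondary ones, a routine primary-over-secondary discrimination.

Step 17
Reactants: 23 primary allylic alcohol
Product: 24 methyl carbonate of 23 (acyclic cyclisation precursor)
Conditions: ClCO2Me, pyridine, CH2Cl2, 0 °C
Reagents that add atoms: methyl chloroformate, COC(=O)Cl
Why: O-acylation of the primary allylic alcohol with methyl chloroformate; pyridine is too weak a base to deprotonate the bis-sulfone, so no C-acylation is expected.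

Step 18
Reactants: 24 allylic methyl carbonate with bis(phenylsulfonyl)methyl terminus
Product: 26 bis-sulfone macrocycle (14-membered ring closed at C2–C3; exocyclic methylene on C1; 6,14-bis-TBS ether; cis-lactone; 10E), via π-allylpalladium zwitterion 25 (not isolated)
Conditions: Pd(PPh3)4 (10 mol %), THF, 65 °C, slow addition of 24 over 12 h, final 0.002 M
Reagents that add atoms: none
Why: Zerovalent palladium ionises the allylic carbonate with loss of CO2 to a cationic π-allylpalladium complex and methoxide, which deprotonates the bis-sulfone (far more acidic than methanol) so that no added base is needed, and the soft carbanion attacks an allyl terminus on the face away from palladium to form C2–C3. The closest known reaction type is the Tsuji–Trost allylic alkylation used for macrocyclisation with bis(sulfonyl)methyl nucleophiles under neutral carbonate conditions. The 14-membered carbocycle closes by attack of C3 on a terminal CH2 of the allyl unit whose central carbon C1 already carries the tether through C14, an exo-type closure that leaves C1=CH2 exocyclic; because both termini are CH2, attack at either gives the same ring and the usual choice between two ring sizes does not arise. No stereocentre is created, and C14 next to the allyl unit lies outside the π-system and keeps its configuration. The selectivity needed is ring closure over oligomerisation, secured by slow addition into a dilute hot catalyst solution, and C- over O-alkylation, secured by the acidity of the bis-sulfone; the lactone, the silyl ethers and the trisubstituted alkene are spectators.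

Step 19
Reactants: 26 bis-sulfone macrocycle
Product: 28 desulfonylated macrocycle (C3 now CH2), via monosulfone 27 (not isolated)
Conditions: sodium amalgam (6% Na in Hg), Na2HPO4, MeOH–THF, −20 °C
Reagents that add atoms: none
Why: Reductive desulfonylation by successive electron transfer and protonation should cleave both C–S bonds in buffered methanol, conditions that the lactone, the silyl ethers and the unactivated alkenes tolerate.

Step 20
Reactants: 28 desulfonylated macrocycle
Product: 29 (10R,11R)-epoxide of 28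
Conditions: D-fructose-derived Shi ketone (1,2:4,5-di-O-isopropylidene-β-D-erythro-2,3-hexodiulo-2,6-pyranose, 30 mol %), KHSO5 (as 2KHSO5·KHSO4·K2SO4), K2CO3, Bu4NHSO4 (cat.), MeCN–CH2(OMe)2–aq. Na2B4O7 buffer, 0 °C
Reagents that add atoms: potassium peroxymonosulfate, [K+].[O-]S(=O)(=O)OO
Why: Shi asymmetric epoxidation, in which the chiral dioxirane should attack the electron-rich E-trisubstituted alkene through a spiro transition state with the facial sense that gives (R,R)-epoxides, here (10R,11R), while the hindered 1,1-disubstituted alkene between two silyloxy-bearing carbons reacts far more slowly.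

Step 21
Reactants: 29 epoxy lactone
Product: 33 α-methylene lactone (6,14-bis-TBS ether of the target), via lithium lactone enolate 30 (not isolated), via α-(dimethylaminomethyl) lactone 31 (not isolated), via quaternary ammonium iodide 32 (not isolated)
Conditions: LDA, THF, −78 °C; CH2=NMe2+ I−, −78 °C to rt; MeI, CH2Cl2, rt; DBU, rt
Reagents that add atoms: Eschenmoser's salt, C=[N+](C)C.[I-]; iodomethane, CI (its methyl stays only in intermediate 32)
Why: Lactone α-methylenation by Mannich reaction of the lithium enolate with Eschenmoser's salt, N-methylation and base-induced elimination of trimethylamine; the enolate is formed at −78 °C where the epoxide is inert, and C8 cannot epimerise.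

Step 22
Reactants: 33 bis-TBS ether of the target
Product: 34 CNP0124069.1 (target)
Conditions: Bu4NF, AcOH, THF, 0 °C to rt
Reagents that add atoms: none
Why: Fluoride cleavage of both secondary silyl ethers under acetic acid buffering, chosen to avoid base-induced migration of the lactone to the C6 hydroxyl and acid-induced attack of the C14 hydroxyl on the epoxide.

**Compound list**

1 | geranyl acetate, (2E)-3,7-dimethylocta-2,6-dien-1-yl acetate | CC(C)=CCC/C(C)=C/COC(C)=O | starting material
2 | (2E,6E)-8-hydroxy-3,7-dimethylocta-2,6-dien-1-yl acetate | CC(=O)OC/C=C(\C)CC/C=C(\C)CO | intermediate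
3 | (2E)-5-[(2R,3R)-3-(hydroxymethyl)-3-methyloxiran-2-yl]-3-methylpent-2-en-1-yl acetate | CC(=O)OC/C=C(\C)CC[C@H]1O[C@]1(C)CO | intermediate
4 | (2E)-5-[(2R,3R)-3-{[(tert-butyldimethylsilyl)oxy]methyl}-3-methyloxiran-2-yl]-3-methylpent-2-en-1-yl acetate | CC(=O)OC/C=C(\C)CC[C@H]1O[C@]1(C)CO[Si](C)(C)C(C)(C)C | intermediate
5 | (2E)-5-[(2R,3R)-3-{[(tert-butyldimethylsilyl)oxy]methyl}-3-methyloxiran-2-yl]-3-methylpent-2-en-1-ol | OC/C=C(\C)CC[C@H]1O[C@]1(C)CO[Si](C)(C)C(C)(C)C | intermediate
6 | (2E,6R)-7-{[(tert-butyldimethylsilyl)oxy]methyl}-3-methylocta-2,7-diene-1,6-diol | CC(C)(C)[Si](C)(C)OCC(=C)[C@H](O)CC/C(C)=C/CO | intermediate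
7 | (2E,6R)-7-{[(tert-butyldimethylsilyl)oxy]methyl}-6-hydroxy-3-methylocta-2,7-dien-1-yl methanesulfonate | CC(C)(C)[Si](C)(C)OCC(=C)[C@H](O)CC/C(C)=C/COS(C)(=O)=O | intermediate
8 | (3R,6E)-8-bromo-2-{[(tert-butyldimethylsilyl)oxy]methyl}-6-methylocta-1,6-dien-3-ol | CC(C)(C)[Si](C)(C)OCC(=C)[C@H](O)CC/C(C)=C/CBr | intermediate
9 | (3R,6E)-8-bromo-3-[(tert-butyldimethylsilyl)oxy]-2-{[(tert-butyldimethylsilyl)oxy]methyl}-6-methylocta-1,6-diene | CC(C)(C)[Si](C)(C)OCC(=C)[C@H](O[Si](C)(C)C(C)(C)C)CC/C(C)=C/CBr | intermediate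
10 | 4-bromofuran-2(5H)-one | O=C1OCC(Br)=C1 | starting material
11 | hexabutylditin | CCCC[Sn](CCCC)(CCCC)[Sn](CCCC)(CCCC)CCCC | starting material
12 | 4-(tributylstannyl)furan-2(5H)-one | O=C1OCC([Sn](CCCC)(CCCC)CCCC)=C1 | intermediate
13 | 4-[(2E,6R)-6-[(tert-butyldimethylsilyl)oxy]-7-{[(tert-butyldimethylsilyl)oxy]methyl}-3-methylocta-2,7-dien-1-yl]furan-2(5H)-one | CC(C)(C)[Si](C)(C)OCC(=C)[C@H](O[Si](C)(C)C(C)(C)C)CC/C(C)=C/CC1=CC(=O)OC1 | intermediate
14 | 2-[(tert-butyldimethylsilyl)oxy]-4-[(2E,6R)-6-[(tert-butyldimethylsilyl)oxy]-7-{[(tert-butyldimethylsilyl)oxy]methyl}-3-methylocta-2,7-dien-1-yl]furan | CC(C)(C)[Si](C)(C)OCC(=C)[C@H](O[Si](C)(C)C(C)(C)C)CC/C(C)=C/Cc1coc(O[Si](C)(C)C(C)(C)C)c1 | intermediate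
15 | (R)-3-bromo-2-methylpropan-1-ol | OC[C@@H](C)CBr | starting material
16 | bis(phenylsulfonyl)methane | O=S(=O)(CS(=O)(=O)c1ccccc1)c1ccccc1 | starting material
17 | sodium bis(phenylsulfonyl)methanide | [Na+].O=S(=O)([CH-]S(=O)(=O)c1ccccc1)c1ccccc1 | intermediate
18 | (S)-2-methyl-4,4-bis(phenylsulfonyl)butan-1-ol | OC[C@@H](C)CC(S(=O)(=O)c1ccccc1)S(=O)(=O)c1ccccc1 | intermediate
19 | (S)-2-methyl-4,4-bis(phenylsulfonyl)butanal | O=C[C@@H](C)CC(S(=O)(=O)c1ccccc1)S(=O)(=O)c1ccccc1 | intermediate
20 | (5R)-5-[(1R,2S)-1-hydroxy-2-methyl-4,4-bis(phenylsulfonyl)butyl]-4-[(2E,6R)-6-[(tert-butyldimethylsilyl)oxy]-7-{[(tert-butyldimethylsilyl)oxy]methyl}-3-methylocta-2,7-dien-1-yl]furan-2(5H)-one | CC(C)(C)[Si](C)(C)OCC(=C)[C@H](O[Si](C)(C)C(C)(C)C)CC/C(C)=C/CC1=CC(=O)O[C@H]1[C@H](O)[C@@H](C)CC(S(=O)(=O)c1ccccc1)S(=O)(=O)c1ccccc1 | intermediate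
21 | (5R)-5-[(1R,2S)-1-[(tert-butyldimethylsilyl)oxy]-2-methyl-4,4-bis(phenylsulfonyl)butyl]-4-[(2E,6R)-6-[(tert-butyldimethylsilyl)oxy]-7-{[(tert-butyldimethylsilyl)oxy]methyl}-3-methylocta-2,7-dien-1-yl]furan-2(5H)-one | CC(C)(C)[Si](C)(C)OCC(=C)[C@H](O[Si](C)(C)C(C)(C)C)CC/C(C)=C/CC1=CC(=O)O[C@H]1[C@H](O[Si](C)(C)C(C)(C)C)[C@@H](C)CC(S(=O)(=O)c1ccccc1)S(=O)(=O)c1ccccc1 | intermediate
22 | (4S,5R)-5-[(1R,2S)-1-[(tert-butyldimethylsilyl)oxy]-2-methyl-4,4-bis(phenylsulfonyl)butyl]-4-[(2E,6R)-6-[(tert-butyldimethylsilyl)oxy]-7-{[(tert-butyldimethylsilyl)oxy]methyl}-3-methylocta-2,7-dien-1-yl]dihydrofuran-2(3H)-one (cis-lactone) | CC(C)(C)[Si](C)(C)OCC(=C)[C@H](O[Si](C)(C)C(C)(C)C)CC/C(C)=C/C[C@H]1CC(=O)O[C@H]1[C@H](O[Si](C)(C)C(C)(C)C)[C@@H](C)CC(S(=O)(=O)c1ccccc1)S(=O)(=O)c1ccccc1 | intermediate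
23 | (4S,5R)-5-[(1R,2S)-1-[(tert-butyldimethylsilyl)oxy]-2-methyl-4,4-bis(phenylsulfonyl)butyl]-4-[(2E,6R)-6-[(tert-butyldimethylsilyl)oxy]-7-(hydroxymethyl)-3-methylocta-2,7-dien-1-yl]dihydrofuran-2(3H)-one | OCC(=C)[C@H](O[Si](C)(C)C(C)(C)C)CC/C(C)=C/C[C@H]1CC(=O)O[C@H]1[C@H](O[Si](C)(C)C(C)(C)C)[C@@H](C)CC(S(=O)(=O)c1ccccc1)S(=O)(=O)c1ccccc1 | intermediate
24 | methyl carbonate of 23: (3R,6E)-3-[(tert-butyldimethylsilyl)oxy]-6-methyl-2-methylidene-8-[(2R,3S)-lactone ring]oct-6-en-1-yl methyl carbonate, the lactone carrying the (1R,2S)-1-[(tert-butyldimethylsilyl)oxy]-2-methyl-4,4-bis(phenylsulfonyl)butyl group | COC(=O)OCC(=C)[C@H](O[Si](C)(C)C(C)(C)C)CC/C(C)=C/C[C@H]1CC(=O)O[C@H]1[C@H](O[Si](C)(C)C(C)(C)C)[C@@H](C)CC(S(=O)(=O)c2ccccc2)S(=O)(=O)c3ccccc3 | intermediate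
25 | π-allylpalladium bis(triphenylphosphine) cation with tethered bis(phenylsulfonyl) carbanion (zwitterion, drawn as its σ-allyl form) | C=C(C[Pd-]([P+](c1ccccc1)(c1ccccc1)c1ccccc1)[P+](c1ccccc1)(c1ccccc1)c1ccccc1)[C@H](O[Si](C)(C)C(C)(C)C)CC/C(C)=C/C[C@H]1CC(=O)O[C@H]1[C@H](O[Si](C)(C)C(C)(C)C)[C@@H](C)C[C-](S(=O)(=O)c1ccccc1)S(=O)(=O)c1ccccc1 | intermediate
26 | bis-sulfone macrocycle: 14-membered carbocycle with 1-methylidene, 3,3-bis(phenylsulfonyl), (5S)-methyl, (6R)- and (14R)-OTBS, (10E)-alkene with 11-methyl, cis-fused γ-lactone (O on C7 (R), CH2C(=O) on C8 (S)) | C=C1CC(S(=O)(=O)c2ccccc2)(S(=O)(=O)c3ccccc3)C[C@H](C)[C@@H](O[Si](C)(C)C(C)(C)C)[C@@H]4OC(=O)C[C@@H]4C/C=C(\C)CC[C@H]1O[Si](C)(C)C(C)(C)C | intermediate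
27 | monosulfone macrocycle (as 26 with one phenylsulfonyl on C3, both C3 epimers) | C=C1CC(S(=O)(=O)c2ccccc2)C[C@H](C)[C@@H](O[Si](C)(C)C(C)(C)C)[C@@H]3OC(=O)C[C@@H]3C/C=C(\C)CC[C@H]1O[Si](C)(C)C(C)(C)C | intermediate
28 | desulfonylated macrocycle (as 26 with C3 = CH2; 5S,6R,7R,8S,14R,10E) | C=C1CCC[C@H](C)[C@@H](O[Si](C)(C)C(C)(C)C)[C@@H]2OC(=O)C[C@@H]2C/C=C(\C)CC[C@H]1O[Si](C)(C)C(C)(C)C | intermediate
29 | (10R,11R)-epoxide of 28 (saturated cis-lactone, 6,14-bis-TBS ether) | C=C1CCC[C@H](C)[C@@H](O[Si](C)(C)C(C)(C)C)[C@@H]2OC(=O)C[C@@H]2C[C@H]2O[C@]2(C)CC[C@H]1O[Si](C)(C)C(C)(C)C | intermediate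
30 | lithium enolate of lactone 29 | C=C1CCC[C@H](C)[C@@H](O[Si](C)(C)C(C)(C)C)[C@@H]2OC(O[Li])=C[C@@H]2C[C@H]2O[C@]2(C)CC[C@H]1O[Si](C)(C)C(C)(C)C | intermediate
31 | α-(dimethylaminomethyl) lactone (as 29 with CH2NMe2 on the lactone α-carbon, both epimers) | C=C1CCC[C@H](C)[C@@H](O[Si](C)(C)C(C)(C)C)[C@@H]2OC(=O)C(CN(C)C)[C@@H]2C[C@H]2O[C@]2(C)CC[C@H]1O[Si](C)(C)C(C)(C)C | intermediate
32 | trimethylammonium iodide of 31 | C=C1CCC[C@H](C)[C@@H](O[Si](C)(C)C(C)(C)C)[C@@H]2OC(=O)C(C[N+](C)(C)C)[C@@H]2C[C@H]2O[C@]2(C)CC[C@H]1O[Si](C)(C)C(C)(C)C.[I-] | intermediate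
33 | 6,14-bis-TBS ether of the target (α-methylene cis-lactone, (10R,11R)-epoxide) | C=C1CCC[C@H](C)[C@@H](O[Si](C)(C)C(C)(C)C)[C@@H]2OC(=O)C(=C)[C@@H]2C[C@H]2O[C@]2(C)CC[C@H]1O[Si](C)(C)C(C)(C)C | intermediate
34 | CNP0124069.1: (5S,6R,7R,8S,10R,11R,14R)-6,14-dihydroxy-5,11-dimethyl-1-methylidene-10,11-epoxycyclotetradecane cis-fused at C7/C8 to an α-methylene-γ-butyrolactone | C=C1CCC[C@H](C)[C@@H](O)[C@@H]2OC(=O)C(=C)[C@@H]2C[C@H]2O[C@]2(C)CC[C@H]1O | target

**Totals and risks**

Total step count: 22. Longest linear sequence: 19 steps (steps 1–7, 9, 10 and 13–22, from geranyl acetate).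

Step 18. The ring closure may lose to intermolecular alkylation (oligomer formation), or attack on the hindered 2-substituted allyl complex may be slow enough for methoxide to open the lactone. The fallback sets out from 23: bromination of the primary allylic alcohol (CBr4, PPh3, CH2Cl2, 0 °C) gives the allylic bromide F1, which is added slowly to Cs2CO3 in DMF at 60 °C at about 0.002 M. The caesium bis-sulfonyl carbanion then closes the ring by direct SN2 displacement (an SN2′ course gives the same constitution because the allyl unit is symmetrical), without palladium or methoxide, and the route is rejoined at 26.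

Step 13. Facial selectivity may be poor at either partner (Felkin against anti-Felkin at the aldehyde, threo against erythro at the furan), and BF3 may strip allylic silyl ethers from the elaborate furan, leaving diastereomers that are hard to separate once the long chain is attached. The fallback reverses the order of fragment union and sets out from 12: TBSOTf and Et3N give the stannyl silyloxyfuran F2, whose BF3·OEt2 aldol addition to 19 should give the small stannyl hydroxy butenolide F3, a bis-sulfone on which the isomers can be separated before the chain is committed. Silylation (TBSOTf, 2,6-lutidine, −78 °C) gives the silyl ether F4, and Stille coupling of F4 with bromide 9 (Pd2(dba)3, AsPh3, THF, 50 °C) rejoins the route at 21.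

Step 20. The conformational bias of the 14-membered ring may oppose the catalyst and erode facial selectivity, or the exocyclic alkene may be over-oxidised. The fallback epoxidises before ring closure, where only catalyst control operates, and sets out from 24: Shi epoxidation with the same ketone (stoichiometric ketone, KHSO5, pH 8 buffer so that the bis-sulfone stays protonated) should give the epoxy carbonate F5. Cyclisation under the step 18 conditions (Pd(PPh3)4, THF, 65 °C, high dilution) gives the epoxy bis-sulfone macrocycle F6, and sodium amalgam desulfonylation rejoins the route at 29.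

**Further compounds**

F1 | step 18 | (4S,5R)-4-[(2E,6R)-7-(bromomethyl)-6-[(tert-butyldimethylsilyl)oxy]-3-methylocta-2,7-dien-1-yl]-5-[(1R,2S)-1-[(tert-butyldimethylsilyl)oxy]-2-methyl-4,4-bis(phenylsulfonyl)butyl]dihydrofuran-2(3H)-one | BrCC(=C)[C@H](O[Si](C)(C)C(C)(C)C)CC/C(C)=C/C[C@H]1CC(=O)O[C@H]1[C@H](O[Si](C)(C)C(C)(C)C)[C@@H](C)CC(S(=O)(=O)c1ccccc1)S(=O)(=O)c1ccccc1
F2 | step 13 | tert-butyldimethyl{[4-(tributylstannyl)furan-2-yl]oxy}silane | CCCC[Sn](CCCC)(CCCC)c1coc(O[Si](C)(C)C(C)(C)C)c1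
F3 | step 13 | (5S)-5-[(1R,2S)-1-hydroxy-2-methyl-4,4-bis(phenylsulfonyl)butyl]-4-(tributylstannyl)furan-2(5H)-one (same spatial arrangement at the ring carbon as in 20) | CCCC[Sn](CCCC)(CCCC)C1=CC(=O)O[C@H]1[C@H](O)[C@@H](C)CC(S(=O)(=O)c1ccccc1)S(=O)(=O)c1ccccc1
F4 | step 13 | (5S)-5-[(1R,2S)-1-[(tert-butyldimethylsilyl)oxy]-2-methyl-4,4-bis(phenylsulfonyl)butyl]-4-(tributylstannyl)furan-2(5H)-one | CCCC[Sn](CCCC)(CCCC)C1=CC(=O)O[C@H]1[C@H](O[Si](C)(C)C(C)(C)C)[C@@H](C)CC(S(=O)(=O)c1ccccc1)S(=O)(=O)c1ccccc1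
F5 | step 20 | (10R,11R)-epoxide of carbonate 24 | COC(=O)OCC(=C)[C@H](O[Si](C)(C)C(C)(C)C)CC[C@@]1(C)O[C@@H]1C[C@H]2CC(=O)O[C@H]2[C@H](O[Si](C)(C)C(C)(C)C)[C@@H](C)CC(S(=O)(=O)c3ccccc3)S(=O)(=O)c4ccccc4
F6 | step 20 | (10R,11R)-epoxide of bis-sulfone macrocycle 26 | C=C1CC(S(=O)(=O)c2ccccc2)(S(=O)(=O)c3ccccc3)C[C@H](C)[C@@H](O[Si](C)(C)C(C)(C)C)[C@@H]4OC(=O)C[C@@H]4C[C@H]5O[C@]5(C)CC[C@H]1O[Si](C)(C)C(C)(C)C
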